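**Remark on the chemistry:** locants C1–C20 follow the briarane numbering of the target (C19 = lactone carbonyl, C16 = ester carbon, C20 = exocyclic methylene carbon, C15 = angular methyl, C18 = lactone methyl). The C5=C6 geometry is taken as drawn (CO2Me cis to C7). Ring A = cyclohexane (C1, C10–C14), ring B = ten-membered carbocycle (C1–C10), ring C = γ-lactone (O–C19–C17–C8–C7). Nothing here has been run; all selectivities are expectations.

## Retrosynthetic overview

1. Target ⇐ acetylation of four secondary hydroxyls ⇐ pentaol 53 ⇐ ring B closed last by Nozaki–Hiyama–Kishi formation of C4–C5 from an (E)-α-bromoacrylate that already carries the C5=C6 geometry.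
2. Ring C ⇐ cross-conjugated 2-bromo-1,3-diene C18=C17(Br)–C8=C7 + CO2 + one oxygen atom in one flask: C17–C19 by carboxylation, O–C7 by 5-endo epoxide opening, C8–OH from the epoxide oxygen.
3. Enabling feature: in ring C the tertiary carbinol C8 lies between C17 (α to the C19 carbonyl) and the O-bearing C7. A C8 that is sp2 with C17 metallated and C7=C8 epoxidisable is the same array one oxidation level lower; CO2 supplies C19 and both lactone oxygens.
4. C9–C10 by syn-selective zirconium aldol of a regiodefined ring A enolate with (Z)-2-bromoenal 16; C1 by cuprate addition anti to the C14 oxygen; C14 by CBS reduction.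
5. Order of ring formation: ring A (from 1) → ring C (key step) → ring B (ring closure at C4–C5).

Key step: step 13

## Route

Step 1
Reactants: 1 1,4-dioxaspiro[4.5]dec-6-en-8-one; 2 iodine
Product: 3 7-iodo-1,4-dioxaspiro[4.5]dec-6-en-8-one
Conditions: I2, pyridine, CH2Cl2, 0→25 °C
Reagents that add atoms: iodine, II
Why: α-Iodination of the enone by pyridine-mediated conjugate addition–iodination–elimination should proceed without touching the ketal; no stereocentre is formed.

Step 2
Reactants: 3 7-iodo-1,4-dioxaspiro[4.5]dec-6-en-8-one; 4 potassium (benzyloxymethyl)trifluoroborate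
Product: 5 7-[(benzyloxy)methyl]-1,4-dioxaspiro[4.5]dec-6-en-8-one
Conditions: Pd(OAc)2 (5 mol %), RuPhos, Cs2CO3, dioxane–H2O, 90 °C
Reagents that add atoms: potassium (benzyloxymethyl)trifluoroborate, [K+].F[B-](F)(F)COCc1ccccc1
Why: Suzuki–Miyaura coupling of the α-iodoenone with an alkoxymethyltrifluoroborate should attach the future C2 carbon; enone and ketal tolerate the aqueous base.

Step 3
Reactants: 5 7-[(benzyloxy)methyl]-1,4-dioxaspiro[4.5]dec-6-en-8-one
Product: 6 (8S)-7-[(benzyloxy)methyl]-1,4-dioxaspiro[4.5]dec-6-en-8-ol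
Conditions: (R)-2-methyl-CBS-oxazaborolidine (10 mol %), BH3·SMe2, THF, −30 °C
Reagents that add atoms: none
Why: Corey–Bakshi–Shibata reduction, in which the α-branched alkenyl arm acts as the large group, so the (R)-catalyst should give the (S)-alcohol that becomes C14.

Step 4
Reactants: 6 (8S)-7-[(benzyloxy)methyl]-1,4-dioxaspiro[4.5]dec-6-en-8-ol; 7 tert-butylchlorodimethylsilane
Product: 8 (8S)-7-[(benzyloxy)methyl]-8-[(tert-butyldimethylsilyl)oxy]-1,4-dioxaspiro[4.5]dec-6-ene
Conditions: TBSCl, imidazole, DMF, 25 °C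
Reagents that add atoms: tert-butylchlorodimethylsilane, C[Si](C)(Cl)C(C)(C)C
Why: Imidazole-mediated silylation of the secondary allylic alcohol; no stereocentre is touched.

Step 5
Reactants: 8 (8S)-7-[(benzyloxy)methyl]-8-[(tert-butyldimethylsilyl)oxy]-1,4-dioxaspiro[4.5]dec-6-ene; 9 water
Product: 10 (4S)-3-[(benzyloxy)methyl]-4-[(tert-butyldimethylsilyl)oxy]cyclohex-2-en-1-one
Conditions: PPTS, acetone–H2O, 50 °C
Reagents that add atoms: water, O
Why: Mild acetal hydrolysis should unveil the C11 ketone in conjugation with the existing alkene while TBS and benzyl ethers survive.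

Step 6
Reactants: 11 (Z)-4-(benzyloxy)but-2-en-1-ol
Product: 13 (E)-4-(benzyloxy)but-2-enal, via (Z)-4-(benzyloxy)but-2-enal 12 (not isolated)
Conditions: MnO2, CH2Cl2, 25 °C; then pyridine (cat.), 25 °C
Reagents that add atoms: none
Why: Chemoselective allylic oxidation, after which the labile (Z)-enal should isomerise under mild base to the thermodynamically preferred (E)-enal.

Step 7
Reactants: 13 (E)-4-(benzyloxy)but-2-enal; 14 bromine
Product: 16 (Z)-4-(benzyloxy)-2-bromobut-2-enal, via 2,3-dibromide 15 (not isolated)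
Conditions: Br2, CH2Cl2, −78 °C; then Et3N, 0 °C
Reagents that add atoms: bromine, BrBr
Why: Bromination–dehydrobromination (anti addition, then E1cB loss of HBr) should give the thermodynamically preferred (Z)-2-bromoenal with Br cis to CH2OBn, which fixes the later C7=C8 geometry.

Step 8
Reactants: 10 (4S)-3-[(benzyloxy)methyl]-4-[(tert-butyldimethylsilyl)oxy]cyclohex-2-en-1-one; 17 lithium dimethylcuprate; 18 chlorotrimethylsilane
Product: 19 {[(3S,4S)-3-[(benzyloxy)methyl]-4-[(tert-butyldimethylsilyl)oxy]-3-methylcyclohex-1-en-1-yl]oxy}trimethylsilane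
Conditions: Me2CuLi (from MeLi and CuI), Me3SiCl, THF, −78 °C
Reagents that add atoms: lithium dimethylcuprate, [Li+].C[Cu-]C; chlorotrimethylsilane, C[Si](C)(C)Cl
Why: Silyl chloride-accelerated cuprate conjugate addition should create the C1 quaternary centre with methyl entering anti to the adjacent C14 silyloxy group and trap the regiodefined enolate as its silyl enol ether.

Step 9
Reactants: 19 {[(3S,4S)-3-[(benzyloxy)methyl]-4-[(tert-butyldimethylsilyl)oxy]-3-methylcyclohex-1-en-1-yl]oxy}trimethylsilane; 16 (Z)-4-(benzyloxy)-2-bromobut-2-enal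
Product: 22 (2S,3S,4S)-3-[(benzyloxy)methyl]-2-[(1S,2Z)-4-(benzyloxy)-2-bromo-1-hydroxybut-2-en-1-yl]-4-[(tert-butyldimethylsilyl)oxy]-3-methylcyclohexan-1-one, via lithium enolate 20 (not isolated), via zirconium enolate 21 (not isolated)
Conditions: MeLi, THF, 0 °C; Cp2ZrCl2, −78 °C; then 16, −78 °C
Reagents that add atoms: (Z)-4-(benzyloxy)-2-bromobut-2-enal, O=C/C(Br)=C/COCc1ccccc1
Why: Aldol addition of the zirconium enolate, which is syn-selective irrespective of enolate geometry (closed transition state), with attack on the enolate face anti to the C1 benzyloxymethyl and C14 silyloxy groups, should set C10 and C9 (9S).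

Step 10
Reactants: 22 aldol adduct; 23 tert-butyldimethylsilyl trifluoromethanesulfonate
Product: 24 (2S,3S,4S)-3-[(benzyloxy)methyl]-2-[(1S,2Z)-4-(benzyloxy)-2-bromo-1-[(tert-butyldimethylsilyl)oxy]but-2-en-1-yl]-4-[(tert-butyldimethylsilyl)oxy]-3-methylcyclohexan-1-one
Conditions: TBSOTf, 2,6-lutidine, CH2Cl2, −78 °C
Reagents that add atoms: tert-butyldimethylsilyl trifluoromethanesulfonate, CC(C)(C)[Si](C)(C)OS(=O)(=O)C(F)(F)F
Why: Low-temperature silylation of the hindered C9 hydroxyl blocks retro-aldol cleavage and later trans-lactonisation to O9.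

Step 11
Reactants: 24 bis-TBS ketone; 25 (trimethylsilyl)methyllithium; 18 chlorotrimethylsilane
Product: 27 C11-masked vinyl bromide (C11 carries OSiMe3 and CH2SiMe3 in place of the ketone; otherwise as 24), via cerium alkoxide 26 (not isolated)
Conditions: Me3SiCH2Li, CeCl3, THF, −78 °C; then Me3SiCl, −78→0 °C
Reagents that add atoms: (trimethylsilyl)methyllithium, [Li]C[Si](C)(C)C; chlorotrimethylsilane, C[Si](C)(C)Cl
Why: Non-basic organocerium 1,2-addition to the hindered, enolisable ketone followed by O-silylation turns C11 into a protected β-hydroxysilane, a Peterson-type mask of the exocyclic methylene that is inert to organolithiums, oxidants and hydrogenation; the C11 configuration is inconsequential.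

Step 12
Reactants: 27 C11-masked vinyl bromide; 28 1,1-dibromoethene
Product: 31 2-bromo-1,3-diene (C8 carries the 1-bromovinyl group C17(Br)=C18H2 with C6 cis to C17; otherwise as 27), via alkenyllithium 29 (not isolated), via alkenylzinc chloride 30 (not isolated)
Conditions: t-BuLi (2.1 equiv), THF, −78 °C; ZnCl2; then CH2=CBr2 (5 equiv), Pd(PPh3)4 (5 mol %), 25→50 °C
Reagents that add atoms: 1,1-dibromoethene, C=C(Br)Br
Why: Bromine–lithium exchange with retention, transmetalation to zinc and Negishi mono-coupling (the geminal dibromide should react faster than the hindered product bromide) attach C17 and C18 with retention of the C7=C8 geometry.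

Step 13
Reactants: 31 2-bromo-1,3-diene; 32 carbon dioxide; 33 potassium peroxymonosulfate
Product: 37 (7S,8S)-α-methylene-β-hydroxy-γ-lactone (ring C closed: O–C19(=O)–C17(=C18H2)–C8(OH)–C7; otherwise as 31), via dienyllithium 34 (not isolated), via dienoic acid 35 (not isolated), via epoxy acid 36 (not isolated)
Conditions: t-BuLi (2.1 equiv), THF, −78 °C; CO2 (1 atm), −78→0 °C; then MeCN–dimethoxymethane, aq. Na2B4O7–EDTA buffer, D-fructose-derived Shi ketone (30 mol %), Oxone (2KHSO5·KHSO4·K2SO4), K2CO3, 0 °C; then aq. KHSO4 to pH 3–4, 25 °C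
Reagents that add atoms: carbon dioxide, O=C=O; potassium peroxymonosulfate, [K+].OOS(=O)(=O)[O-]
Why: Bromine–lithium exchange gives the 2-lithio-1,3-diene 34, which adds to CO2 at C17 (C17–C19 bond) to give dienoate 35; the dioxirane of the Shi ketone then epoxidises C7=C8, the only electron-rich alkene (the C17=C18 acrylate is electron-poor, the C11 methylene is masked), and on mild acidification the carboxyl group opens the epoxide at C7 with inversion (O–C7 bond) while the epoxide oxygen stays on C8 as the tertiary hydroxyl. The closest known reaction types are carboxylation of alkenyllithiums with CO2, Shi epoxidation of trisubstituted alkenes and conjugated dienes, and conversion of β,γ-epoxy acids into β-hydroxy-γ-lactones. Ring C closes by an anti 5-endo-tet epoxide opening; attack at C8 is disfavoured because it would give a strained β-lactone at a fully substituted carbon that the adjacent acrylate deactivates towards ionisation. C8 is set by reagent control (spiro transition state of the dioxirane, expected to give the (7R,8S)-epoxide), and C7 by the fixed C7=C8 geometry (C6 cis to C17) together with the stereospecific inversion. The step needs regioselective C–C bond formation (secured by the position of the C–Br bond), chemoselective epoxidation (secured by the electronic difference between the two alkenes and the C11 mask) and 5-endo rather than 4-exo closure (secured by ring strain and the electron-poor C17=C18 unit).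

Step 14
Reactants: 37 α-methylene-β-hydroxy-γ-lactone
Product: 39 (17R)-α-methyl-β-hydroxy-γ-lactone (C17 bears H and CH3 with CH3 cis to the C8 hydroxyl; benzyl ethers retained), via 17-epi lactone 38 (not isolated)
Conditions: RhCl(PPh3)3 (5 mol %), H2 (1 atm), benzene, 25 °C; then DBU, toluene, 50 °C
Reagents that add atoms: none
Why: Homogeneous hydrogenation reduces the only alkene (benzyl ethers untouched), and DBU should then equilibrate C17 through the lactone enolate to the thermodynamically preferred 17R epimer, in which the methyl group is trans to the bulky C9 branch.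

Step 15
Reactants: 39 (17R)-α-methyl-β-hydroxy-γ-lactone
Product: 40 lactone diol (primary hydroxyls at C6 and on the C2 carbon; otherwise as 39)
Conditions: H2 (1 atm), Pd(OH)2/C, EtOAc, 25 °C
Reagents that add atoms: none
Why: Hydrogenolysis of both benzyl ethers; the substrate has no alkene or halide at this stage and silyl ethers are stable.

Step 16
Reactants: 40 lactone diol
Product: 41 dialdehyde (C2 and C6 as CHO)
Conditions: Dess–Martin periodinane, NaHCO3, CH2Cl2, 0→25 °C
Reagents that add atoms: none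
Why: Buffered Dess–Martin oxidation of both primary alcohols; the tertiary C8 hydroxyl cannot be oxidised and the non-basic medium should leave C7 unepimerised.

Step 17
Reactants: 42 methyl bis(2,2,2-trifluoroethyl)phosphonoacetate; 14 bromine
Product: 44 methyl 2-bromo-2-[bis(2,2,2-trifluoroethoxy)phosphoryl]acetate, via dibromophosphonate 43 (not isolated)
Conditions: Br2, aq. NaOH, 0 °C; then SnCl2, EtOH–H2O, 0 °C
Reagents that add atoms: bromine, BrBr
Why: Haloform-type dibromination of the active methylene by hypobromite, then selective reductive removal of one bromine, should give the monobromo Horner–Wadsworth–Emmons reagent.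

Step 18
Reactants: 41 dialdehyde; 44 methyl 2-bromo-2-[bis(2,2,2-trifluoroethoxy)phosphoryl]acetate
Product: 45 (E)-α-bromoacrylate aldehyde (C7–C6H=C5(Br)CO2Me with C7 cis to the ester; C2 still CHO)
Conditions: 44 (1.0 equiv), t-BuOK, 18-crown-6, THF, −78 °C
Reagents that add atoms: methyl 2-bromo-2-[bis(2,2,2-trifluoroethoxy)phosphoryl]acetate, COC(=O)C(Br)P(=O)(OCC(F)(F)F)OCC(F)(F)F
Why: Horner–Wadsworth–Emmons olefination with the electron-poor bis(trifluoroethyl) phosphonate (Still–Gennari-type kinetic control) should place C7 cis to the ester, and should occur only at the α-oxygenated C6 aldehyde because the C2 aldehyde is neopentylic.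

Step 19
Reactants: 45 (E)-α-bromoacrylate aldehyde; 46 allyltributylstannane
Product: 47 (2S)-homoallylic alcohol (C2 bears OH and the allyl group C3H2–CH=CH2)
Conditions: allylSnBu3, (S)-BINOL (20 mol %), Ti(OiPr)4 (10 mol %), 4 Å MS, CH2Cl2, −20 °C
Reagents that add atoms: allyltributylstannane, C=CC[Sn](CCCC)(CCCC)CCCC
Why: Keck asymmetric allylation of the remaining aldehyde, in which the BINOL–titanium catalyst should control the new C2 centre (2S); lactone and bromoacrylate are inert to the allylstannane.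

Step 20
Reactants: 47 (2S)-homoallylic alcohol; 48 sodium periodate
Product: 50 β-hydroxy aldehyde (C2 OH; C4 as CHO), via 1,2-diol 49 (not isolated)
Conditions: OsO4 (2 mol %), NaIO4, 2,6-lutidine, dioxane–H2O, 25 °C
Reagents that add atoms: sodium periodate, [Na+].[O-]I(=O)(=O)=O
Why: Lemieux–Johnson cleavage of the only electron-rich alkene; the bromoacrylate is too electron-poor to be dihydroxylated and the C11 methylene is still masked.

Step 21
Reactants: 50 β-hydroxy aldehyde
Product: 52 macrocyclic diol (ring B closed at C4–C5; free OH at C2, C4 (4R) and C8; TBS ethers at C9 and C14; C11 masked), via alkenylchromium dichloride 51 (not isolated)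
Conditions: CrCl2 (10 equiv), NiCl2 (2 mol %), DMSO, 25 °C, 0.002 M
Reagents that add atoms: none
Why: Nozaki–Hiyama–Kishi reaction: nickel-catalysed activation of the alkenyl bromide, transmetalation to chromium and addition to the C4 aldehyde should close the ten-membered ring B with retention of the C5=C6 geometry; the 4R configuration (1,3-syn to the C2 hydroxyl) is expected from attack on the exposed aldehyde face of the chain held by ring A and ring C.

Step 22
Reactants: 52 macrocyclic diol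
Product: 53 pentaol (free OH at C2, C4, C8, C9 and C14; C11(20) exocyclic methylene)
Conditions: HF (48 % aq.), MeCN, 0→25 °C
Reagents that add atoms: none
Why: Aqueous HF should cleave the trimethylsilyl and both TBS ethers and effect the acid-mediated Peterson elimination of the β-hydroxysilane, which can only give the exocyclic C11(20) alkene.

Step 23
Reactants: 53 pentaol; 54 acetic anhydride
Product: 55 CNP0209369.3
Conditions: Ac2O, pyridine, DMAP (cat.), CH2Cl2, 0→25 °C
Reagents that add atoms: acetic anhydride, CC(=O)OC(C)=O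
Why: Acetylation of the four secondary hydroxyls; the tertiary C8 hydroxyl is too hindered to react under these conditions.

## Compound list

1 | 1,4-dioxaspiro[4.5]dec-6-en-8-one | O=C1C=CC2(CC1)OCCO2 | starting material
2 | iodine | II | starting material
3 | 7-iodo-1,4-dioxaspiro[4.5]dec-6-en-8-one | O=C1C(I)=CC2(CC1)OCCO2 | intermediate
4 | potassium (benzyloxymethyl)trifluoroborate | [K+].F[B-](F)(F)COCc1ccccc1 | starting material
5 | 7-[(benzyloxy)methyl]-1,4-dioxaspiro[4.5]dec-6-en-8-one | O=C1C(COCc2ccccc2)=CC2(CC1)OCCO2 | intermediate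
6 | (8S)-7-[(benzyloxy)methyl]-1,4-dioxaspiro[4.5]dec-6-en-8-ol | O[C@H]1CCC2(OCCO2)C=C1COCc1ccccc1 | intermediate
7 | tert-butylchlorodimethylsilane | C[Si](C)(Cl)C(C)(C)C | starting material
8 | (8S)-7-[(benzyloxy)methyl]-8-[(tert-butyldimethylsilyl)oxy]-1,4-dioxaspiro[4.5]dec-6-ene | CC(C)(C)[Si](C)(C)O[C@H]1CCC2(OCCO2)C=C1COCc1ccccc1 | intermediate
9 | water | O | starting material
10 | (4S)-3-[(benzyloxy)methyl]-4-[(tert-butyldimethylsilyl)oxy]cyclohex-2-en-1-one (ring A enone; ring C4 = C14) | O=C1CC[C@H](O[Si](C)(C)C(C)(C)C)C(COCc2ccccc2)=C1 | intermediate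
11 | (Z)-4-(benzyloxy)but-2-en-1-ol | OC/C=C\COCc1ccccc1 | starting material
12 | (Z)-4-(benzyloxy)but-2-enal | O=C/C=C\COCc1ccccc1 | intermediate
13 | (E)-4-(benzyloxy)but-2-enal | O=C/C=C/COCc1ccccc1 | intermediate
14 | bromine | BrBr | starting material
15 | 4-(benzyloxy)-2,3-dibromobutanal (racemic anti adduct) | O=CC(Br)C(Br)COCc1ccccc1 | intermediate
16 | (Z)-4-(benzyloxy)-2-bromobut-2-enal | O=C/C(Br)=C/COCc1ccccc1 | intermediate
17 | lithium dimethylcuprate | [Li+].C[Cu-]C | starting material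
18 | chlorotrimethylsilane | C[Si](C)(C)Cl | starting material
19 | {[(3S,4S)-3-[(benzyloxy)methyl]-4-[(tert-butyldimethylsilyl)oxy]-3-methylcyclohex-1-en-1-yl]oxy}trimethylsilane (C1 methyl trans to C14 OTBS) | C[Si](C)(C)OC1=C[C@@](C)(COCc2ccccc2)[C@@H](O[Si](C)(C)C(C)(C)C)CC1 | intermediate
20 | lithium enolate of the C11 ketone (C10=C11) | [Li]OC1=C[C@@](C)(COCc2ccccc2)[C@@H](O[Si](C)(C)C(C)(C)C)CC1 | intermediate
21 | chlorobis(cyclopentadienyl)zirconium enolate of the C11 ketone | Cl[Zr](OC1=C[C@@](C)(COCc2ccccc2)[C@@H](O[Si](C)(C)C(C)(C)C)CC1)(C1C=CC=C1)C1C=CC=C1 | intermediate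
22 | (2S,3S,4S)-3-[(benzyloxy)methyl]-2-[(1S,2Z)-4-(benzyloxy)-2-bromo-1-hydroxybut-2-en-1-yl]-4-[(tert-butyldimethylsilyl)oxy]-3-methylcyclohexan-1-one (syn aldol; C9 cis to C15) | O=C1CC[C@H](O[Si](C)(C)C(C)(C)C)[C@](C)(COCc2ccccc2)[C@H]1[C@H](O)/C(Br)=C/COCc1ccccc1 | intermediate
23 | tert-butyldimethylsilyl trifluoromethanesulfonate | CC(C)(C)[Si](C)(C)OS(=O)(=O)C(F)(F)F | starting material
24 | C9-O-TBS ether of 22 | O=C1CC[C@H](O[Si](C)(C)C(C)(C)C)[C@](C)(COCc2ccccc2)[C@H]1[C@H](O[Si](C)(C)C(C)(C)C)/C(Br)=C/COCc1ccccc1 | intermediate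
25 | (trimethylsilyl)methyllithium | [Li]C[Si](C)(C)C | starting material
26 | dichlorocerium alkoxide of the C11 adduct (C11 bears O–CeCl2 and CH2SiMe3; C11 configuration undefined) | Cl[Ce](Cl)OC1(C[Si](C)(C)C)CC[C@H](O[Si](C)(C)C(C)(C)C)[C@](C)(COCc2ccccc2)[C@H]1[C@H](O[Si](C)(C)C(C)(C)C)/C(Br)=C/COCc1ccccc1 | intermediate
27 | C11-masked vinyl bromide (C11 bears OSiMe3 and CH2SiMe3; C8 bears Br cis to C6; 9S) | C[Si](C)(C)OC1(C[Si](C)(C)C)CC[C@H](O[Si](C)(C)C(C)(C)C)[C@](C)(COCc2ccccc2)[C@H]1[C@H](O[Si](C)(C)C(C)(C)C)/C(Br)=C/COCc1ccccc1 | intermediate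
28 | 1,1-dibromoethene | C=C(Br)Br | starting material
29 | C8 alkenyllithium from 27 | C[Si](C)(C)OC1(C[Si](C)(C)C)CC[C@H](O[Si](C)(C)C(C)(C)C)[C@](C)(COCc2ccccc2)[C@H]1[C@H](O[Si](C)(C)C(C)(C)C)/C([Li])=C/COCc1ccccc1 | intermediate
30 | C8 alkenylzinc chloride from 27 | C[Si](C)(C)OC1(C[Si](C)(C)C)CC[C@H](O[Si](C)(C)C(C)(C)C)[C@](C)(COCc2ccccc2)[C@H]1[C@H](O[Si](C)(C)C(C)(C)C)/C([Zn]Cl)=C/COCc1ccccc1 | intermediate
31 | 2-bromo-1,3-diene C18H2=C17(Br)–C8=C7H–C6H2OBn (C6 cis to C17; C9 trans to C6) | C[Si](C)(C)OC1(C[Si](C)(C)C)CC[C@H](O[Si](C)(C)C(C)(C)C)[C@](C)(COCc2ccccc2)[C@H]1[C@H](O[Si](C)(C)C(C)(C)C)/C(C(Br)=C)=C/COCc1ccccc1 | intermediate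
32 | carbon dioxide | O=C=O | starting material
33 | potassium peroxymonosulfate (active component of Oxone) | [K+].OOS(=O)(=O)[O-] | starting material
34 | 2-lithio-1,3-diene (Li on C17) | C[Si](C)(C)OC1(C[Si](C)(C)C)CC[C@H](O[Si](C)(C)C(C)(C)C)[C@](C)(COCc2ccccc2)[C@H]1[C@H](O[Si](C)(C)C(C)(C)C)/C(C([Li])=C)=C/COCc1ccccc1 | intermediate
35 | dienoic acid (C19O2H on C17; C17=C18H2; C7=C8) | C[Si](C)(C)OC1(C[Si](C)(C)C)CC[C@H](O[Si](C)(C)C(C)(C)C)[C@](C)(COCc2ccccc2)[C@H]1[C@H](O[Si](C)(C)C(C)(C)C)/C(C(=C)C(=O)O)=C/COCc1ccccc1 | intermediate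
36 | (7R,8S)-7,8-epoxy acid | C[Si](C)(C)OC1(C[Si](C)(C)C)CC[C@H](O[Si](C)(C)C(C)(C)C)[C@](C)(COCc2ccccc2)[C@H]1[C@H](O[Si](C)(C)C(C)(C)C)[C@@]2(C(=C)C(=O)O)O[C@@H]2COCc1ccccc1 | intermediate
37 | (7S,8S)-α-methylene-β-hydroxy-γ-lactone (ring C; C17=C18H2; benzyl ethers on C6–O and on the C2 carbon) | C[Si](C)(C)OC1(C[Si](C)(C)C)CC[C@H](O[Si](C)(C)C(C)(C)C)[C@](C)(COCc2ccccc2)[C@H]1[C@H](O[Si](C)(C)C(C)(C)C)[C@]2(O)C(=C)C(=O)O[C@H]2COCc1ccccc1 | intermediate
38 | (17S)-α-methyl lactone (17-epimer; CH3 cis to C9) | C[Si](C)(C)OC1(C[Si](C)(C)C)CC[C@H](O[Si](C)(C)C(C)(C)C)[C@](C)(COCc2ccccc2)[C@H]1[C@H](O[Si](C)(C)C(C)(C)C)[C@]2(O)[C@H](C)C(=O)O[C@H]2COCc1ccccc1 | intermediate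
39 | (7S,8S,17R)-α-methyl-β-hydroxy-γ-lactone (CH3 cis to C8–OH) | C[Si](C)(C)OC1(C[Si](C)(C)C)CC[C@H](O[Si](C)(C)C(C)(C)C)[C@](C)(COCc2ccccc2)[C@H]1[C@H](O[Si](C)(C)C(C)(C)C)[C@]2(O)[C@@H](C)C(=O)O[C@H]2COCc1ccccc1 | intermediate
40 | lactone diol (CH2OH at C6 and on C1) | C[Si](C)(C)OC1(C[Si](C)(C)C)CC[C@H](O[Si](C)(C)C(C)(C)C)[C@](C)(CO)[C@H]1[C@H](O[Si](C)(C)C(C)(C)C)[C@]2(O)[C@@H](C)C(=O)O[C@H]2CO | intermediate
41 | dialdehyde (C2 and C6 as CHO) | C[Si](C)(C)OC1(C[Si](C)(C)C)CC[C@H](O[Si](C)(C)C(C)(C)C)[C@](C)(C=O)[C@H]1[C@H](O[Si](C)(C)C(C)(C)C)[C@]2(O)[C@@H](C)C(=O)O[C@H]2C=O | intermediate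
42 | methyl bis(2,2,2-trifluoroethyl)phosphonoacetate | COC(=O)CP(=O)(OCC(F)(F)F)OCC(F)(F)F | starting material
43 | methyl 2,2-dibromo-2-[bis(2,2,2-trifluoroethoxy)phosphoryl]acetate | COC(=O)C(Br)(Br)P(=O)(OCC(F)(F)F)OCC(F)(F)F | intermediate
44 | methyl 2-bromo-2-[bis(2,2,2-trifluoroethoxy)phosphoryl]acetate | COC(=O)C(Br)P(=O)(OCC(F)(F)F)OCC(F)(F)F | intermediate
45 | (E)-α-bromoacrylate aldehyde (C7 cis to CO2Me; C2 as CHO) | C[Si](C)(C)OC1(C[Si](C)(C)C)CC[C@H](O[Si](C)(C)C(C)(C)C)[C@](C)(C=O)[C@H]1[C@H](O[Si](C)(C)C(C)(C)C)[C@]2(O)[C@@H](C)C(=O)O[C@H]2/C=C(/Br)C(=O)OC | intermediate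
46 | allyltributylstannane | C=CC[Sn](CCCC)(CCCC)CCCC | starting material
47 | (2S)-homoallylic alcohol | C[Si](C)(C)OC1(C[Si](C)(C)C)CC[C@H](O[Si](C)(C)C(C)(C)C)[C@](C)([C@@H](O)CC=C)[C@H]1[C@H](O[Si](C)(C)C(C)(C)C)[C@]2(O)[C@@H](C)C(=O)O[C@H]2/C=C(/Br)C(=O)OC | intermediate
48 | sodium periodate | [Na+].[O-]I(=O)(=O)=O | starting material
49 | 1,2-diol from the terminal alkene (new carbinol centre undefined) | C[Si](C)(C)OC1(C[Si](C)(C)C)CC[C@H](O[Si](C)(C)C(C)(C)C)[C@](C)([C@@H](O)CC(O)CO)[C@H]1[C@H](O[Si](C)(C)C(C)(C)C)[C@]2(O)[C@@H](C)C(=O)O[C@H]2/C=C(/Br)C(=O)OC | intermediate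
50 | β-hydroxy aldehyde (C2 OH; C4 as CHO) | C[Si](C)(C)OC1(C[Si](C)(C)C)CC[C@H](O[Si](C)(C)C(C)(C)C)[C@](C)([C@@H](O)CC=O)[C@H]1[C@H](O[Si](C)(C)C(C)(C)C)[C@]2(O)[C@@H](C)C(=O)O[C@H]2/C=C(/Br)C(=O)OC | intermediate
51 | C5 alkenylchromium dichloride | C[Si](C)(C)OC1(C[Si](C)(C)C)CC[C@H](O[Si](C)(C)C(C)(C)C)[C@](C)([C@@H](O)CC=O)[C@H]1[C@H](O[Si](C)(C)C(C)(C)C)[C@]2(O)[C@@H](C)C(=O)O[C@H]2/C=C(/[Cr](Cl)Cl)C(=O)OC | intermediate
52 | macrocyclic diol (ring B closed; 2S,4R free OH; C8 OH; TBS at O9 and O14; C11 masked) | C[Si](C)(C)OC1(C[Si](C)(C)C)CC[C@H](O[Si](C)(C)C(C)(C)C)[C@]2(C)[C@@H](O)C[C@@H](O)/C(C(=O)OC)=C/[C@@H]3OC(=O)[C@H](C)[C@@]3(O)[C@@H](O[Si](C)(C)C(C)(C)C)[C@@H]12 | intermediate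
53 | pentaol (2,4,8,9,14-pentahydroxy; 11(20)-methylene) | C=C1CC[C@H](O)[C@]2(C)[C@@H](O)C[C@@H](O)/C(C(=O)OC)=C/[C@@H]3OC(=O)[C@H](C)[C@@]3(O)[C@@H](O)[C@@H]12 | intermediate
54 | acetic anhydride | CC(=O)OC(C)=O | starting material
55 | CNP0209369.3: methyl (1R,2S,4R,5Z,7S,8S,9S,10S,14S,17R)-2,4,9,14-tetraacetoxy-8-hydroxy-19-oxo-7,19-epoxybriara-5,11(20)-dien-16-oate | C=C1CC[C@H](OC(C)=O)[C@]2(C)[C@@H](OC(C)=O)C[C@@H](OC(C)=O)/C(C(=O)OC)=C/[C@@H]3OC(=O)[C@H](C)[C@@]3(O)[C@@H](OC(C)=O)[C@@H]12 | target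

## Step count and risks

Total steps: 23. Longest linear sequence: 20 (steps 1–5, 8–16, 18–23).

**Step 13 (key step).** What may go wrong: protonation or incomplete formation of the dienyllithium; loss of facial selectivity in the epoxidation if the bias of the C9 stereocentre opposes the catalyst; hydrolytic or 4-exo opening of the epoxide in place of 5-endo lactonisation. The fallback sets out from vinyl bromide 27 and returns at 37. The alkenylzinc from 27 (t-BuLi, ZnCl2) is coupled with methyl 2-bromoacrylate under Pd(PPh3)4 catalysis, which brings in C17–C19 as a preformed acrylate and gives methyl dienoate F1. Shi epoxidation of F1 gives epoxy ester F2, which can be isolated and its configuration checked. LiOH hydrolysis and acidification then give 37 by the same 5-endo opening.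

**Step 14.** What may go wrong: hydrogen is delivered to the less hindered face, giving the 17-epimer, and the base equilibration may stay incomplete or open the β-hydroxy lactone by retro-aldol cleavage. The fallback sets out from bromodiene 31 and returns at 39. Carboxylation alone (t-BuLi, CO2) gives dienoic acid 35, now isolated. Ru(OAc)2[(R)-BINAP]-catalysed hydrogenation of this 2-substituted acrylic acid sets C17 by catalyst control before the ring exists and gives the α-methyl β,γ-unsaturated acid F3. Shi epoxidation of F3 with acid-induced lactonisation then gives 39 directly.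

**Step 21.** What may go wrong: oligomerisation instead of ten-membered ring closure, and poor facial selectivity at C4. The fallback sets out from dialdehyde 41 and returns at 52, closing ring B at C2–C3 instead. Chemoselective Knoevenagel condensation of the C6 aldehyde with methyl acetoacetate (piperidinium acetate) gives alkylidene acetoacetate F4. Intramolecular boron aldol reaction of its methyl ketone with the C2 aldehyde (Bu2BOTf, i-Pr2NEt) gives macrocyclic β-hydroxy enone F5. Narasaka–Prasad 1,3-syn reduction (Et2BOMe, NaBH4) then sets C4 from C2 and gives 52.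

## Further compounds

F1 | step 13 | methyl dienoate (methyl ester of 35) | C[Si](C)(C)OC1(C[Si](C)(C)C)CC[C@H](O[Si](C)(C)C(C)(C)C)[C@](C)(COCc2ccccc2)[C@H]1[C@H](O[Si](C)(C)C(C)(C)C)/C(C(=C)C(=O)OC)=C/COCc1ccccc1
F2 | step 13 | (7R,8S)-epoxy ester (methyl ester of 36) | C[Si](C)(C)OC1(C[Si](C)(C)C)CC[C@H](O[Si](C)(C)C(C)(C)C)[C@](C)(COCc2ccccc2)[C@H]1[C@H](O[Si](C)(C)C(C)(C)C)[C@@]2(C(=C)C(=O)OC)O[C@@H]2COCc1ccccc1
F3 | step 14 | (17R)-α-methyl β,γ-unsaturated acid | C[Si](C)(C)OC1(C[Si](C)(C)C)CC[C@H](O[Si](C)(C)C(C)(C)C)[C@](C)(COCc2ccccc2)[C@H]1[C@H](O[Si](C)(C)C(C)(C)C)/C([C@@H](C)C(=O)O)=C/COCc1ccccc1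
F4 | step 21 | alkylidene acetoacetate (C7 cis to CO2Me; C2 as CHO) | C[Si](C)(C)OC1(C[Si](C)(C)C)CC[C@H](O[Si](C)(C)C(C)(C)C)[C@](C)(C=O)[C@H]1[C@H](O[Si](C)(C)C(C)(C)C)[C@]2(O)[C@@H](C)C(=O)O[C@H]2/C=C(/C(C)=O)C(=O)OC
F5 | step 21 | macrocyclic β-hydroxy enone (C2 OH; C4 ketone) | C[Si](C)(C)OC1(C[Si](C)(C)C)CC[C@H](O[Si](C)(C)C(C)(C)C)[C@]2(C)[C@@H](O)CC(=O)/C(C(=O)OC)=C/[C@@H]3OC(=O)[C@H](C)[C@@]3(O)[C@@H](O[Si](C)(C)C(C)(C)C)[C@@H]12
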